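## Structural features

The target is an achiral diaryl ether: two benzene rings, A and B, are joined only through the oxygen between a5 and b1, and there is no stereocenter. Ring A is pentasubstituted (a1 CH2OH, a3 Br, a4 OH, a5 O-aryl, a6 Br, hydrogen only on a2), and ring B likewise (b1 O-aryl, b2 CH2OH, b4 Br, b5 and b6 OH, hydrogen only on b3). The ether oxygen is flanked by two ortho substituents on each ring (a4–OH and a6–Br; b2–CH2OH and b6–OH), so a direct aryl–oxygen coupling would have to join two fully hindered positions. The fragile parts are the two hydroxymethyl groups, each para to a phenolic hydroxyl (a1/a4 and b2/b5) and so prone to ionise to quinone methides under acid. The b5/b6 catechol is air-sensitive, and the three aryl bromides exclude hydrogenolysis and low-valent metals late in the route. The real difficulty is ring A: a3–Br is ortho to the a4 hydroxyl and easy to place, but a6–Br is meta to it, between the ether carbon a5 and the carbinol-bearing a1, where no phenol-directed bromination will go. Read as a carbocycle, a3–a4–a5–a6 is a cyclohexane-1,2-dione monoaryl enol ether with bromine on both α-carbons. The key step uses this: a3 to a6 come from a 2-aryloxy-3-silyloxybutadiene, a1 and a2 from an acrylate, and the bromines enter while the ring is not yet, or only just, aromatic.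

## Logic of the disconnections

18 ⇒ 17. The two hydroxymethyl carbons (on a1 and b2) are taken back to methyl ester carbons. Both carbinols are para-hydroxybenzylic and cannot survive Lewis acid or electrophilic bromine, so they are unveiled last. Everything upstream is then carried as robust esters. The forward step needs a hydride reagent that reduces two esters in the presence of three phenoxides and three aryl bromides.

17 ⇒ 16. The b5 and b6 hydroxyls are returned to methyl ethers (two O–CH3 bonds). These ethers come with 1 and shield the catechol through every bromination. The cleavage must spare the diaryl ether and the methyl esters and must precede the appearance of any benzylic alcohol.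

16 ⇒ 15. The a3–Br bond is cut. In 15, a3 is the only open position ortho to the a4 hydroxyl, the para position a1 is blocked, and b3 on ring B is deactivated, so one equivalent of electrophilic bromine has a single sensible destination.

15 ⇒ 13. Aromatic ring A is traced to a cyclohexenone by adding two hydrogens (a2–a3 saturated, a1 sp3). The a6 bromine cannot be introduced on an arene, so it must already be on the ring before aromatisation. 13 carries it as the β-bromide of a 2-aryloxyenone. The forward step is a single dehydrogenation that must leave the vinyl bromide and the aryl enol ether intact.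

13 ⇒ 11. The a6–Br bond is cut. In 11, a6 is the β-carbon of an aryl enol ether, and after attack of bromine the only hydrogen next to the cationic a5 is the one on a6. The elimination must go through the a5 bromide and not through the ester α-hydrogen on a1, which calls for a weak base.

11 ⇒ 10. The a5=a6 double bond and the a4 carbonyl are traced to an allylic amine on a6 and a silyl enol ether (a6–N and O–Si bonds restored). The amine is the leaving group that gives 11 the oxidation level of a dione monoenol ether without an oxidant. The forward step needs acid mild enough to leave the aryl enol ether unhydrolysed.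

10 ⇒ 8 + 9. The bonds a2–a3 and a6–a1 are cut, the key disconnection. Ring A falls into a four-carbon diene that already carries both oxygens, the ether oxygen on a5 included, and the two-carbon unit 9 that brings a1 with its carboxyl carbon. The hexasubstituted arene and its hindered ether are reduced to an acyclic enol ether. The forward step must be regioselective: a3 has to bond to the β-carbon of 9.

8 ⇒ 7 ⇒ 6. The O–Si bond and then the a5=a6 bond are cut. The a6 carbon is introduced as a one-carbon amide acetal at the methylene of 6 that lies between the carbonyl and the aryloxy oxygen. The condensation must occur at that CH2 and not at the methyl group, and the silylation must enolise the methyl ketone without touching the ring B ester.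

6 ⇒ 4 + 5. The O–CH2 bond that becomes the a5–O bond is cut. The ether oxygen is attached to the future a5 while that carbon is an unhindered primary sp3 centre, so an SN2 alkylation replaces a doubly ortho-substituted diaryl ether coupling. The forward step needs a base too weak to trigger aldol or Dieckmann chemistry.

4 ⇒ 3 ⇒ 2 ⇒ 1. The b4–Br bond, then the methyl of the ether ortho to the ester (restored retrosynthetically), then the ester methyl are removed. Bromination of 3 is directed para to the free hydroxyl. The selective cleavage in 2 relies on chelation to the neighbouring carbonyl, and 1 is a cheap commercial acid with all three oxygens of ring B in place.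

## Other disconnections considered

Alternative 1: Ring A is cut at a5–a6 and a1–a2.
- Forward step: thermal [4+2] cycloaddition of the pyrone A1 with the bromoalkyne ester A2, followed by decarboxylative loss of the lactone bridge, would give the fully aromatic diaryl ether A3.
- In its favour: ring A arrives aromatic, with both bromines and all oxygens placed in one operation. Only ether cleavage and ester reduction remain after A3. On step economy after the key step this is better than the chosen plan, which needs four steps (8–11) to reach the same substitution pattern in 16.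
- Against it here: the a5–a6 bond joins two fully substituted carbons beside the bulky aryloxy group. The 3-aryloxy and 4-methoxy donors of A1 polarise the pyrone termini in opposite senses, so the required orientation is not clearly favoured and is also the more crowded one. Pyrone–alkyne cycloadditions usually need temperatures that a bromoalkyne tolerates poorly. A1 is a trisubstituted pyrone that needs its own multistep synthesis. A3 has a third methyl ether to cleave.
- Comparison: on structure the two plans are equal in forming ring A on a pre-existing aryl–oxygen bond. On mechanism, A3 is secured by irreversible decarboxylation, but regiocontrol rests on opposed substituent effects, whereas in step 7 the amino and silyloxy groups reinforce each other. The shorter end game of the alternative is paid for by a longer, less certain front end.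

Alternative 2: Ring A is cut at a5–a6 and a6–a1, so that a6 is a one-carbon unit.
- Forward step: dibromocarbene A5 would add to the tetrasubstituted enol ether double bond of the cyclopentene ketal A4. The dibromocyclopropane would open with loss of bromide and of a proton from a2 to give the ring-expanded bromodiene A6.
- In its favour: a6–Br is placed with complete positional certainty, because a6 is the carbene carbon. This is better than step 9 of the chosen plan, where the same bromine depends on an addition–elimination that must outrun a competing loss of HBr. The five-membered precursor is cheap, and A6 is one hydrolysis and tautomerisation away from a phenol.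
- Against it here: the double bond of A4 is tetrasubstituted, flanked by a ketal and a 2,6-disubstituted aryloxy group, and less nucleophilic than an alkyl enol ether, so carbene addition is doubtful. The a1 substituent arrives as a methyl group and would need a late benzylic oxidation on an electron-rich bromophenol. Ring B carries a masked aldehyde that also needs adjustment, and a3–Br still requires a phenol bromination.
- Comparison: step counts are about equal. The alternative is better at a6, but its weakest step lies at the end (methyl to hydroxymethyl), whereas in the chosen plan a1 arrives from 9 as an ester that needs only hydride reduction.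

Alternative 3: Ring B is cut at b1–b2.
- Forward step: under amine base the aryloxymethylene carbon of the tricarbonyl chain A7 would add to the α-keto ester carbonyl. Dehydration and two enolisations would deliver the catechol A8.
- In its favour: the aromatisation is redox-neutral and needs no oxidant. The catechol appears unprotected, so ring B needs no ether cleavage, which is better on protecting-group economy than steps 2 and 12 of the chosen plan. The ether oxygen is attached by alkylating a phenol with an α-halo ketone, the same tactic as in step 4 (equal on this point).
- Against it here: the key step builds ring B, which simple aromatic chemistry supplies in three steps from 1. Ring A, with its a6 bromine meta to the a4 oxygen, would have to be prepared by substitution chemistry that has no directing group for that position, so the central problem is left unsolved. A7 is a polyelectrophile with a 1,2-dione and a 1,4-dicarbonyl unit, prone to hydration, benzilic-type rearrangement and reclosure to a furan. Its preparation by oxidative opening of a furan and alkene reduction must tolerate aryl bromides. The b4 bromine must still be added to A8.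
- Comparison: on mechanism the aldol aromatisation is milder than anything in steps 8–11. On structure it addresses the easy ring, so the overall step count would not fall.

Key step: step 7

Remarks on the chemistry:
- The target has no stereocenter. The chiral intermediates 10–14 are carried as racemates or diastereomer mixtures, and all their stereocenters disappear by step 10.
- A cycloadduct of the amine-free 2-aryloxy-3-silyloxybutadiene would be the enediol diether of an α-aryloxy ketone, one oxidation level below a dione monoenol ether, and its regiochemistry would rest only on silyloxy being a better donor than aryloxy. The diene 8 therefore carries one extra, traceless dimethylamino group on the a6 terminus, which leaves in step 8; the bonds formed, the ring closed and the carbon–oxygen skeleton of diene and adduct are unchanged.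

## Route

Step 1
Reactants: 1 2,3,4-trimethoxybenzoic acid
Product: 2 methyl 2,3,4-trimethoxybenzoate
Conditions: MeOH, H2SO4 (cat.), reflux
Reagents that add atoms: methanol, CO
Why: Fischer esterification; the ester is needed both as the chelating group for step 2 and as the precursor of the b2 hydroxymethyl group.

Step 2
Reactants: 2 methyl 2,3,4-trimethoxybenzoate
Product: 3 methyl 2-hydroxy-3,4-dimethoxybenzoate
Conditions: BCl3 (1.2 equiv), CH2Cl2, −10 → 0 °C; then H2O
Reagents that add atoms: none
Why: Chelation-controlled ether cleavage: BCl3 binds between the ester carbonyl and the ortho methoxy oxygen and chloride removes only that methyl group; the 3- and 4-methoxy groups lack this assistance.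

Step 3
Reactants: 3 methyl 2-hydroxy-3,4-dimethoxybenzoate
Product: 4 methyl 5-bromo-2-hydroxy-3,4-dimethoxybenzoate
Conditions: NBS (1.05 equiv), MeCN, 0 → 20 °C
Reagents that add atoms: N-bromosuccinimide, O=C1CCC(=O)N1Br
Why: Electrophilic aromatic bromination; C5 is para to the free hydroxyl and ortho to the 4-methoxy group, whereas C6 is deactivated by the adjacent ester.

Step 4
Reactants: 4 methyl 5-bromo-2-hydroxy-3,4-dimethoxybenzoate; 5 chloroacetone
Product: 6 methyl 5-bromo-3,4-dimethoxy-2-(2-oxopropoxy)benzoate
Conditions: K2CO3, KI (cat.), acetone, 50 °C
Reagents that add atoms: none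
Why: Williamson ether synthesis with in situ Finkelstein activation; the hindered phenoxide attacks a primary α-halo ketone, and carbonate is too weak a base to drive a Dieckmann-type closure onto the neighbouring ester.

Step 5
Reactants: 6 methyl 5-bromo-3,4-dimethoxy-2-(2-oxopropoxy)benzoate
Product: 7 methyl 5-bromo-2-{[(1Z)-1-(dimethylamino)-3-oxobut-1-en-2-yl]oxy}-3,4-dimethoxybenzoate
Conditions: Me2NCH(OMe)2 (1.5 equiv), toluene, 90 °C
Reagents that add atoms: N,N-dimethylformamide dimethyl acetal, COC(OC)N(C)C
Why: Aminomethylenation of an active methylene by an amide acetal; the CH2 between the carbonyl and the aryloxy oxygen is the more acidic α-position, and condensation there is the usual outcome with aryloxy- and alkoxyacetones. Loss of two methanol molecules gives the push–pull enaminone with the amino group trans to the acetyl group (Z).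

Step 6
Reactants: 7 methyl 5-bromo-2-{[(1Z)-1-(dimethylamino)-3-oxobut-1-en-2-yl]oxy}-3,4-dimethoxybenzoate
Product: 8 methyl 5-bromo-2-({(1Z)-3-[(tert-butyldimethylsilyl)oxy]-1-(dimethylamino)buta-1,3-dien-2-yl}oxy)-3,4-dimethoxybenzoate
Conditions: NaN(SiMe3)2 (1.05 equiv), THF, −78 °C; then TBSCl, −78 → 20 °C
Reagents that add atoms: tert-butyldimethylsilyl chloride, CC(C)(C)[Si](C)(C)Cl
Why: Deprotonation of the acetyl methyl group, the only enolisable position of the vinylogous amide, and O-silylation of the cross-conjugated enolate is the standard preparation of 1-amino-3-silyloxybutadienes. At −78 °C the hindered ring B ester should not be attacked, and the crude diene is used at once.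

Step 7
Reactants: 8 methyl 5-bromo-2-({(1Z)-3-[(tert-butyldimethylsilyl)oxy]-1-(dimethylamino)buta-1,3-dien-2-yl}oxy)-3,4-dimethoxybenzoate; 9 methyl acrylate
Product: 10 methyl 5-bromo-2-{[2-[(tert-butyldimethylsilyl)oxy]-6-(dimethylamino)-5-(methoxycarbonyl)cyclohex-1-en-1-yl]oxy}-3,4-dimethoxybenzoate (racemic cis/trans mixture)
Conditions: 9 (3 equiv), toluene, 20 → 40 °C, acid-free glassware
Reagents that add atoms: none
Why: A concerted but asynchronous, normal-demand Diels–Alder reaction: the HOMO of the diene, raised by the a6 amino and a4 silyloxy groups, has its largest coefficient at a3, which bonds to the β-carbon a2 of the acrylate while a6 bonds to the ester-bearing a1. The closest known reaction type is the cycloaddition of 1-amino-3-silyloxybutadienes with acrylates, which runs near room temperature. The six-membered carbocycle is closed by a suprafacial [4+2] addition in which both σ-bonds (a2–a3 and a6–a1) form in the same step. Two stereocenters arise, a1 and a6; their relative configuration follows from endo/exo competition, no control is sought, the adduct is racemic, and both centres are erased later (a6 in step 8, a1 in step 10). The selectivity that matters is regiochemical: the ester must end up 1,4 to a4 and adjacent to a6, which is secured because the amino and silyloxy donors reinforce each other and outweigh the opposing influence of the weakly donating, electron-poor aryloxy group on a5. The push–pull C=C of the diene rotates easily, so the s-cis conformer with the amino group pointing outward is accessible. Acid is excluded so that the amine is not lost before the ring is closed.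

Step 8
Reactants: 10 methyl 5-bromo-2-{[2-[(tert-butyldimethylsilyl)oxy]-6-(dimethylamino)-5-(methoxycarbonyl)cyclohex-1-en-1-yl]oxy}-3,4-dimethoxybenzoate
Product: 11 methyl 5-bromo-3,4-dimethoxy-2-{[3-(methoxycarbonyl)-6-oxocyclohex-1-en-1-yl]oxy}benzoate (racemic)
Conditions: HCl (1 M aq., 2 equiv), THF, 0 °C
Reagents that add atoms: none
Why: Protonation of the allylic amine lets the silyl enol ether expel it in a vinylogous β-elimination, and desilylation of the resulting silyloxocarbenium ion gives the 2-aryloxyenone (the known acid work-up of aminosilyloxy cycloadducts). The a6 stereocenter disappears, so both diastereomers of 10 converge.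

Step 9
Reactants: 11 methyl 5-bromo-3,4-dimethoxy-2-{[3-(methoxycarbonyl)-6-oxocyclohex-1-en-1-yl]oxy}benzoate
Product: 13 methyl 5-bromo-2-{[2-bromo-3-(methoxycarbonyl)-6-oxocyclohex-1-en-1-yl]oxy}-3,4-dimethoxybenzoate (racemic), via dibromide 12 (not isolated)
Conditions: Br2 (1.05 equiv), CH2Cl2, −78 °C; then pyridine (3 equiv), −78 → 20 °C
Reagents that add atoms: bromine, BrBr
Why: Electrophilic bromine attacks a6, the β-carbon of the aryl enol ether, to give 12; its a5 bromide is an α-halo ether that ionises, and the only hydrogen next to cationic a5 is on a6, so HBr is lost in an addition–elimination known for 2-alkoxyenones. Pyridine is too weak a base to remove the ester α-hydrogen on a1, which would cost the a6 bromine.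

Step 10
Reactants: 13 methyl 5-bromo-2-{[2-bromo-3-(methoxycarbonyl)-6-oxocyclohex-1-en-1-yl]oxy}-3,4-dimethoxybenzoate
Product: 15 methyl 5-bromo-2-[2-bromo-6-hydroxy-3-(methoxycarbonyl)phenoxy]-3,4-dimethoxybenzoate, via bromoenone 14 (not isolated)
Conditions: CuBr2 (2.2 equiv), LiBr (1 equiv), MeCN, 80 °C
Reagents that add atoms: none
Why: CuBr2 brominates the enol of the ketone at a3, and loss of HBr gives a cyclohexadienone that tautomerises to the phenol (the known CuBr2/LiBr aromatisation of cyclohexenones). Bromination at a1 or a5 through the extended enol would lose HBr to the same phenol, so the site of halogenation is not critical; the a1 stereocenter disappears.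

Step 11
Reactants: 15 methyl 5-bromo-2-[2-bromo-6-hydroxy-3-(methoxycarbonyl)phenoxy]-3,4-dimethoxybenzoate
Product: 16 methyl 5-bromo-2-[2,5-dibromo-6-hydroxy-3-(methoxycarbonyl)phenoxy]-3,4-dimethoxybenzoate
Conditions: NBS (1.05 equiv), iPr2NH (10 mol %), CH2Cl2, 0 → 20 °C
Reagents that add atoms: N-bromosuccinimide, O=C1CCC(=O)N1Br
Why: Electrophilic aromatic bromination ortho to the free a4 hydroxyl; a3 is the only open ortho position, the para position a1 is blocked by the ester, and b3 on ring B is deactivated by its ortho ester.

Step 12
Reactants: 16 methyl 5-bromo-2-[2,5-dibromo-6-hydroxy-3-(methoxycarbonyl)phenoxy]-3,4-dimethoxybenzoate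
Product: 17 methyl 5-bromo-2-[2,5-dibromo-6-hydroxy-3-(methoxycarbonyl)phenoxy]-3,4-dihydroxybenzoate
Conditions: BBr3 (5 equiv), CH2Cl2, −78 → 0 °C; then H2O
Reagents that add atoms: none
Why: Lewis-acid cleavage of the two aryl methyl ethers by SN2 attack of bromide on the boron-complexed methyl groups; at 0 °C the methyl esters and the diaryl ether should survive, and no benzylic alcohol is yet present to be turned into a bromide.

Step 13
Reactants: 17 methyl 5-bromo-2-[2,5-dibromo-6-hydroxy-3-(methoxycarbonyl)phenoxy]-3,4-dihydroxybenzoate
Product: 18 6-bromo-3-[2,5-dibromo-6-hydroxy-3-(hydroxymethyl)phenoxy]-4-(hydroxymethyl)benzene-1,2-diol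
Conditions: iBu2AlH (10 equiv), THF, −78 → 20 °C; aq. potassium sodium tartrate
Reagents that add atoms: none
Why: Excess iBu2AlH first converts the three phenols into aluminium phenoxides and then reduces both methyl esters to primary alcohols without touching aryl bromides. The neutral tartrate work-up avoids acid that would ionise the para-hydroxybenzyl alcohols.

## Compound list

1 | 2,3,4-trimethoxybenzoic acid | COc1ccc(C(=O)O)c(OC)c1OC | starting material
2 | methyl 2,3,4-trimethoxybenzoate | COC(=O)c1ccc(OC)c(OC)c1OC | intermediate
3 | methyl 2-hydroxy-3,4-dimethoxybenzoate | COC(=O)c1ccc(OC)c(OC)c1O | intermediate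
4 | methyl 5-bromo-2-hydroxy-3,4-dimethoxybenzoate | COC(=O)c1cc(Br)c(OC)c(OC)c1O | intermediate
5 | chloroacetone | CC(=O)CCl | starting material
6 | methyl 5-bromo-3,4-dimethoxy-2-(2-oxopropoxy)benzoate | COC(=O)c1cc(Br)c(OC)c(OC)c1OCC(C)=O | intermediate
7 | methyl 5-bromo-2-{[(1Z)-1-(dimethylamino)-3-oxobut-1-en-2-yl]oxy}-3,4-dimethoxybenzoate | CN(C)/C=C(\Oc1c(C(=O)OC)cc(Br)c(OC)c1OC)C(C)=O | intermediate
8 | methyl 5-bromo-2-({(1Z)-3-[(tert-butyldimethylsilyl)oxy]-1-(dimethylamino)buta-1,3-dien-2-yl}oxy)-3,4-dimethoxybenzoate | CN(C)/C=C(\Oc1c(C(=O)OC)cc(Br)c(OC)c1OC)C(=C)O[Si](C)(C)C(C)(C)C | intermediate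
9 | methyl acrylate | C=CC(=O)OC | starting material
10 | methyl 5-bromo-2-{[2-[(tert-butyldimethylsilyl)oxy]-6-(dimethylamino)-5-(methoxycarbonyl)cyclohex-1-en-1-yl]oxy}-3,4-dimethoxybenzoate (racemic cis/trans mixture) | COC(=O)C1CCC(O[Si](C)(C)C(C)(C)C)=C(Oc2c(C(=O)OC)cc(Br)c(OC)c2OC)C1N(C)C | intermediate
11 | methyl 5-bromo-3,4-dimethoxy-2-{[3-(methoxycarbonyl)-6-oxocyclohex-1-en-1-yl]oxy}benzoate (racemic) | COC(=O)C1CCC(=O)C(Oc2c(C(=O)OC)cc(Br)c(OC)c2OC)=C1 | intermediate
12 | methyl 5-bromo-2-{[1,2-dibromo-3-(methoxycarbonyl)-6-oxocyclohexyl]oxy}-3,4-dimethoxybenzoate (diastereomer mixture, not isolated) | COC(=O)C1CCC(=O)C(Br)(Oc2c(C(=O)OC)cc(Br)c(OC)c2OC)C1Br | intermediate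
13 | methyl 5-bromo-2-{[2-bromo-3-(methoxycarbonyl)-6-oxocyclohex-1-en-1-yl]oxy}-3,4-dimethoxybenzoate (racemic) | COC(=O)C1CCC(=O)C(Oc2c(C(=O)OC)cc(Br)c(OC)c2OC)=C1Br | intermediate
14 | methyl 5-bromo-2-{[2,5-dibromo-3-(methoxycarbonyl)-6-oxocyclohex-1-en-1-yl]oxy}-3,4-dimethoxybenzoate (diastereomer mixture, not isolated) | COC(=O)C1CC(Br)C(=O)C(Oc2c(C(=O)OC)cc(Br)c(OC)c2OC)=C1Br | intermediate
15 | methyl 5-bromo-2-[2-bromo-6-hydroxy-3-(methoxycarbonyl)phenoxy]-3,4-dimethoxybenzoate | COC(=O)c1ccc(O)c(Oc2c(C(=O)OC)cc(Br)c(OC)c2OC)c1Br | intermediate
16 | methyl 5-bromo-2-[2,5-dibromo-6-hydroxy-3-(methoxycarbonyl)phenoxy]-3,4-dimethoxybenzoate | COC(=O)c1cc(Br)c(O)c(Oc2c(C(=O)OC)cc(Br)c(OC)c2OC)c1Br | intermediate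
17 | methyl 5-bromo-2-[2,5-dibromo-6-hydroxy-3-(methoxycarbonyl)phenoxy]-3,4-dihydroxybenzoate | COC(=O)c1cc(Br)c(O)c(Oc2c(C(=O)OC)cc(Br)c(O)c2O)c1Br | intermediate
18 | 6-bromo-3-[2,5-dibromo-6-hydroxy-3-(hydroxymethyl)phenoxy]-4-(hydroxymethyl)benzene-1,2-diol | OCc1cc(Br)c(O)c(Oc2c(CO)cc(Br)c(O)c2O)c1Br | target

## Step count and least certain steps

Total step count: 13. Longest linear sequence: 13 steps, from 1 to 18; 5 and 9 are commercial and enter in steps 4 and 7.

Step 7 (key step). The cycloaddition may be slow because the 2-aryloxy group crowds the s-cis conformer, while hydrolysis of the moisture-sensitive aminodiene and polymerisation of the acrylate compete. The fallback drops the amino group and accepts a thermal reaction with bromine making up the oxidation level. Setting out from 6, α-methylenation at the aryloxy-bearing carbon [(CH2O)n, iPr2NH·CF3CO2H, THF, 65 °C] should give the enone methyl 5-bromo-3,4-dimethoxy-2-[(3-oxobut-1-en-2-yl)oxy]benzoate F1. Soft enolisation (TBSOTf, Et3N, CH2Cl2, 0 °C) should give the diene methyl 5-bromo-2-({3-[(tert-butyldimethylsilyl)oxy]buta-1,3-dien-2-yl}oxy)-3,4-dimethoxybenzoate F2. Heating with 9 (toluene, BHT, 100 °C) should give the enediol diether methyl 5-bromo-2-{[2-[(tert-butyldimethylsilyl)oxy]-5-(methoxycarbonyl)cyclohex-1-en-1-yl]oxy}-3,4-dimethoxybenzoate F3, with regiocontrol resting only on the silyloxy group being the stronger donor. Bromine at −78 °C should convert F3 into the bromoketone methyl 5-bromo-2-{[1-bromo-5-(methoxycarbonyl)-2-oxocyclohexyl]oxy}-3,4-dimethoxybenzoate F4 (not isolated), and Et3N should remove HBr to rejoin the route at 11.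

Step 6. Claisen-type attack of the sodium enolate, or of the amide base, on the ring B methyl ester may compete with O-silylation. The fallback replaces enolate chemistry by electrophilic activation, so that no carbanion ever meets the ester. Setting out from 7, TBSOTf (CH2Cl2, −78 °C) should silylate the carbonyl oxygen to the vinylogous iminium salt N-{2-[4-bromo-2,3-dimethoxy-6-(methoxycarbonyl)phenoxy]-3-[(tert-butyldimethylsilyl)oxy]but-2-en-1-ylidene}-N-methylmethanaminium trifluoromethanesulfonate F5. Its C-methyl group is acidic enough for Et3N to deprotonate it, which returns to the route at 8.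

Step 9. Elimination across a6–a1 through the ester α-hydrogen may strip the new a6 bromine and lead on to a bromine-free phenol, and ionisation of the a5 bromide next to the carbonyl may be slow. The fallback avoids base altogether. Setting out from 11, bromine (3.1 equiv) in acetic acid at 20 → 50 °C should carry out the addition–elimination at a6, the dehydrogenation and the a3 bromination in one acid-mediated operation, passing through 13 and 15 without isolation and rejoining the route at 16. This fallback makes no compound beyond those of the compound list (F0).

Step 10. Halogenation may stray to the newly formed phenol or to ring B before all of 13 is consumed, giving mixtures, or loss of HBr may be incomplete. The fallback dehydrogenates without halogen. Setting out from 13, DDQ (1.2 equiv, 1,4-dioxane, 90 °C) should abstract hydride from the dienol and return to the route at 15. It makes no compound beyond those of the compound list (F0).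

Step 13. Reduction of the ring A ester may stall, because the para aluminium phenoxide deactivates it, or the para-hydroxybenzylic C–O bonds may ionise during work-up and give oligomers. The fallback changes the order of events. Setting out from 16, iBu2AlH should reduce the esters while the catechol is still methylated, giving the diol 3,6-dibromo-2-[4-bromo-6-(hydroxymethyl)-2,3-dimethoxyphenoxy]-4-(hydroxymethyl)phenol F6. BBr3 should cleave the ethers and convert both carbinols into bromides, giving 6-bromo-4-(bromomethyl)-3-[2,5-dibromo-3-(bromomethyl)-6-hydroxyphenoxy]benzene-1,2-diol F7. Brief solvolysis in dilute aqueous acetone over CaCO3 should then return to the route at 18.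

## Further compounds

F1 | step 7 | methyl 5-bromo-3,4-dimethoxy-2-[(3-oxobut-1-en-2-yl)oxy]benzoate | COC(=O)c1cc(Br)c(OC)c(OC)c1OC(=C)C(C)=O
F2 | step 7 | methyl 5-bromo-2-({3-[(tert-butyldimethylsilyl)oxy]buta-1,3-dien-2-yl}oxy)-3,4-dimethoxybenzoate | C=C(O[Si](C)(C)C(C)(C)C)C(=C)Oc1c(C(=O)OC)cc(Br)c(OC)c1OC
F3 | step 7 | methyl 5-bromo-2-{[2-[(tert-butyldimethylsilyl)oxy]-5-(methoxycarbonyl)cyclohex-1-en-1-yl]oxy}-3,4-dimethoxybenzoate (racemic) | COC(=O)C1CCC(O[Si](C)(C)C(C)(C)C)=C(Oc2c(C(=O)OC)cc(Br)c(OC)c2OC)C1
F4 | step 7 | methyl 5-bromo-2-{[1-bromo-5-(methoxycarbonyl)-2-oxocyclohexyl]oxy}-3,4-dimethoxybenzoate (diastereomer mixture) | COC(=O)C1CCC(=O)C(Br)(Oc2c(C(=O)OC)cc(Br)c(OC)c2OC)C1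
F5 | step 6 | N-{2-[4-bromo-2,3-dimethoxy-6-(methoxycarbonyl)phenoxy]-3-[(tert-butyldimethylsilyl)oxy]but-2-en-1-ylidene}-N-methylmethanaminium trifluoromethanesulfonate | C[N+](C)=CC(Oc1c(C(=O)OC)cc(Br)c(OC)c1OC)=C(C)O[Si](C)(C)C(C)(C)C.[O-]S(=O)(=O)C(F)(F)F
F0 | step 9 | none | none
F0 | step 10 | none | none
F6 | step 13 | 3,6-dibromo-2-[4-bromo-6-(hydroxymethyl)-2,3-dimethoxyphenoxy]-4-(hydroxymethyl)phenol | OCc1cc(Br)c(O)c(Oc2c(CO)cc(Br)c(OC)c2OC)c1Br
F7 | step 13 | 6-bromo-4-(bromomethyl)-3-[2,5-dibromo-3-(bromomethyl)-6-hydroxyphenoxy]benzene-1,2-diol | BrCc1cc(Br)c(O)c(Oc2c(CBr)cc(Br)c(O)c2O)c1Br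
A1 | alternative 1 | methyl 5-bromo-2-[(5-bromo-4-methoxy-2-oxo-2H-pyran-3-yl)oxy]-3,4-dimethoxybenzoate | COC(=O)c1cc(Br)c(OC)c(OC)c1OC1=C(OC)C(Br)=COC1=O
A2 | alternative 1 | methyl 3-bromoprop-2-ynoate | COC(=O)C#CBr
A3 | alternative 1 | methyl 2,5-dibromo-3-[4-bromo-2,3-dimethoxy-6-(methoxycarbonyl)phenoxy]-4-methoxybenzoate | COC(=O)c1cc(Br)c(OC)c(Oc2c(C(=O)OC)cc(Br)c(OC)c2OC)c1Br
A4 | alternative 2 | 6-[4-bromo-6-(1,3-dioxolan-2-yl)-2,3-dimethoxyphenoxy]-7-methyl-1,4-dioxaspiro[4.4]non-6-ene | CC1=C(Oc2c(C3OCCO3)cc(Br)c(OC)c2OC)C2(CC1)OCCO2
A5 | alternative 2 | dibromocarbene | Br[C]Br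
A6 | alternative 2 | 7-bromo-6-[4-bromo-6-(1,3-dioxolan-2-yl)-2,3-dimethoxyphenoxy]-8-methyl-1,4-dioxaspiro[4.5]deca-6,8-diene | CC1=CCC2(OCCO2)C(Oc3c(C4OCCO4)cc(Br)c(OC)c3OC)=C1Br
A7 | alternative 3 | ethyl 7-[2,5-dibromo-6-methoxy-3-(methoxycarbonyl)phenoxy]-2,5,6-trioxoheptanoate | CCOC(=O)C(=O)CCC(=O)C(=O)COc1c(OC)c(Br)cc(C(=O)OC)c1Br
A8 | alternative 3 | ethyl 2-[2,5-dibromo-6-methoxy-3-(methoxycarbonyl)phenoxy]-3,4-dihydroxybenzoate | CCOC(=O)c1ccc(O)c(O)c1Oc1c(OC)c(Br)cc(C(=O)OC)c1Br
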